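The earlier runs and the new flask were computed on assumed constants; scatter was added.

At early times Wednesday's flask lost Z at a steady pace, so I began there.

| flask | Z | G | remark | time |
|---|---|---|---|---|
| Wednesday's | 0.50 M | 2.8 M | run made earlier |  |
| amber | 0.50 M | 2.00 M |  | 2.0 min |
| green | 0.50 M | 2.00 M |  | 2.5 min |

Wednesday's run (percent of the Z charged)

| time / s | E / % | Z / % | Q / % | D / % |
|---|---|---|---|---|
| 10.0 | 0 | 96.8 | 2.9 | 0.3 |
| 25.0 | 0 | 91.4 | 7.9 | 0.1 |
| 50.0 | 0 | 82.7 | 12.8 | 1.9 |
| 80.0 | 0.4 | 74.7 | 17.4 | 5.5 |

(readings scatter by 0.5 percentage points)

- percentages count the Z that a species holds: one L or E counts as two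
- D is meant together with its L
- what may be going on: G + Q -> D; G + D -> J; Z + D <-> L; Z + D -> E; Z + G -> Q
- in an amount of D, one L counts as one D

* which of these there is most of at the end, counted by the Z in it, amber (D / Z / E / Q)
* which of these there is most of at the end, counted by the Z in it, green (D / Z / E / Q)
* final amount of the leader among these, as a percentage of the Z charged, in amber
* final amount of the leader among these, as a percentage of the Z charged, in green

I called dose the charged G times the elapsed time. Wednesday's last reading gave 0.0781 M⁻¹ min⁻¹ for the Z constant, the natural logarithm of charge over Z left, divided by the dose. The reading at 25.0 s gave 0.0771 M⁻¹ min⁻¹, so within the scatter the constant did not drift. That is pseudo-first-order behaviour in Z. At the last reading 2 percentage points of the charge were unaccounted for, against 25 points of Z lost. Whatever held them sits inside a constant read from Z itself.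

Then I built the ladder for amber. Amber ran 2.0 min. Q's life toward D, read from the D gain between the last two readings, came to 2.94 min, longer than that run, so I expected Q still to be climbing at the end. Z's life was 6.40 min, longer again. The Z lost would cost G 6.71% of its charge.

Amber's dose was 1.07 of Wednesday's last, and green's 1.34, so the constant had to stretch a short way. I reckoned 73.2% Z left in amber and 67.7% in green. Each exceeded the rest of the charge, so Z would lead.

The forecast named Z in amber and Z in green, with 73% and 67.5%, which lay 0.20 points and 0.20 points below my figures. It said “Z stays the leader in both runs”.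

The flasks gave Z at 73.0% in amber and Z at 67.2% in green.

    G + Q → D (k = 0.00214 M⁻¹ s⁻¹)
    G + D → J (k = 6.64 × 10⁻⁴ M⁻¹ s⁻¹)
    Z + D ⇌ L, settled at all times (K = 3.60 M⁻¹)
    Z + D → E (k = 0.00659 M⁻¹ s⁻¹)
    Z + G → Q (k = 0.00120 M⁻¹ s⁻¹)

My figures stood 0.20 points above amber and 0.50 points above green. The neighbour of amber charged with 1.2 M of G and read at 2.00 min had 0.643 of Wednesday's last dose. The Z constant gives 82.9% Z left there, and that neighbour held 83.4%. Its Q stood at 13.1%.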